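Saturday's flask receives 0.302 equivalents of coupling partner against 1.10 in Friday's, and the meeting turned on that comparison.

the same everywhere: coupling partner 0.121 M (fed, over 1.0 h)

| run | starting material | temperature | remark | time |
|---|---|---|---|---|
| south | 0.16 M | 8 °C | run made earlier |  |
| west | 0.62 M | 24 °C | run made earlier |  |
| Saturday's | 0.40 M |  | at 0 °C throughout | 2.5 d |
| Friday's | 0.11 M |  | at 0 °C until 1.0 h, from then on at 30 °C | 2.5 d |

- south (time / h: target / %, starting material / %): 3.00: 15.9, 28.1; 8.00: 18.1, 24.6; 15.0: 16.2, 24.1; 25.0: 16.7, 23.9; 30.0: 17.8, 24.7; 40.0: 16.8, 24.4
- west (time / h: target / %, starting material / %): 1.00: 3.6, 81.0; 2.00: 3.9, 80.5; 3.00: 3.3, 81.6; 5.00: 3.2, 80.6; 8.00: 4.8, 81.2; 12.0: 4.8, 81.5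

(standard deviation of a reading: 0.5 percentage points)

* which of the two ends with the higher amount of target, in percent of the starting material charged ("neither" if they lie within 2 percentage points) (Saturday's / Friday's / neither)
* target at the end, in percent of the starting material charged, Saturday's
* target at the end, in percent of the starting material charged, Friday's



The first speaker reported that starting material had stopped falling in both earlier runs. The south run had consumed 75.6 % of its starting material at 40.0 h against 0.756 equivalents charged, and the west run 18.5 % at 12.0 h against 0.195. She concluded that coupling partner was the limiting reagent in both, consumed one to one.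

The second speaker read 22.6 % of the turnover as target from the south readings after 8.00 h and 20.8 % from the west readings. She proposed carrying their mean, 21.7 %, as the target share of turnover, target formed per unit of starting material consumed, a selectivity.

She then solved the two ends and joined them. For a one-to-one coupling run to its end, she said, the fraction of the charge turned over equals the equivalents below one equivalent and is the whole charge above one. Her own reckoning, share times the smaller of one and the equivalents, gave 6.55 % for Saturday's and 21.7 % for Friday's.

The forecaster, whose figures stand apart from that reckoning, entered Friday's as the higher flask, with 6.6 % for Saturday's and 22 % for Friday's, and noted of the two earlier runs: “The two changes could be cancelling, so this is uncertain.”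

The simulation gave 6.82 % for Saturday's and 20.9 % for Friday's, so Friday's ends higher.

    starting material + coupling partner → target (k = 5.50 × 10⁻⁴ /M/s, Ea = 53.0 kJ/mol)
    starting material + coupling partner → isomer of the product (k = 6.90 × 10⁻⁴ /M/s, Ea = 67.0 kJ/mol)
    starting material + coupling partner → second isomer (k = 0.00120 /M/s, Ea = 47.0 kJ/mol)
    (constants at 0 °C)

Saturday's turned over 30.2 % of its starting material by the end, at a share of 22.5 % against the carried 21.7 %, and Friday's ended at a share of 20.9 %. With the difference in starting-material concentration taken away, Saturday's rises from 6.82 % to 22.5 %. The difference in temperature programme is not the reason: without it Saturday's stands at 6.58 %. The neighbouring flask, Saturday's recipe with 0.048 M of coupling partner, has 0.120 equivalents, reckons to 2.60 % by the carried share and holds 2.70 %.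

(The runs were generated by integration for an exercise, and the scatter is random.)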